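A direct plan would acylate 1,2,3,5-tetramethoxybenzene A1 with methoxyacetyl chloride A2 and AlCl3, one ortho methyl being lost in the same flask, to give hydroxy ketone A3. It would then C-aroylate A3 with 2-methoxybenzoyl chloride A4 and cyclodehydrate the product to the fully methylated flavone A5 before ending with AlCl3 cleavage of the 5-OMe. Its weakest steps would be:
(a) the acylation with in-flask demethylation: AlCl3 must choose one of the two OMe groups flanking the new carbonyl, and this choice alone decides between the 5,7,8- and the 5,6,7-pattern;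
(b) the aroylation of the phenoxide–enolate of A3: O- and C-acylation by a hindered acid chloride compete under excess strong base;
(c) the final peri-demethylation of A5: it undoes a methylation that built nothing and puts the chelated 3-OMe at risk in the last step.

**Retrosynthetic overview**
Ring A is 3,4,5-trimethoxyphenol in disguise: its OH is the 5-OH, and the oxygen of one flanking OMe is O1, already bound to C8a next to the 8-OMe/7-OMe pair. Ring C is cut at both bonds of C4 (aryl iodide + CO + 2-ethynylanisole joined around the carbonyl) and at O1–C2, which closes last by 6-endo iodocyclization in which that OMe loses its methyl. C3–I then becomes C3–OMe. Rings A and B are bought; only ring C is formed. The 5-oxygen is never methylated, the ring oxygen is fixed by the geometry of the ynone, and no enolate is acylated.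

Key step: step 3

Remark: flavone numbering is used (O1, C2, C3, C4, C4a, C5–C8, C8a; ring B primed); the target is achiral, so no stereocentre has to be set.

Step 1
Reactants: 1 3,4,5-trimethoxyphenol
Product: 3 2-iodo-3,4,5-trimethoxyphenyl acetate, via iodophenol 2 (not isolated)
Conditions: NIS (1.0 equiv), MeCN, 0 °C, dark; then pyridine, Ac2O (2 equiv), DMAP (cat.), 0 °C → rt
Reagents that add atoms: N-iodosuccinimide, O=C1CCC(=O)N1I; acetic anhydride, CC(=O)OC(C)=O
Why: Electrophilic aromatic iodination can only take place at one of the two equivalent positions ortho to OH (the only free ring positions), and O-acetylation of the crude iodophenol then silences the future 5-oxygen as a nucleophile with a group that the conditions of the last step remove.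

Step 2
Reactants: 3 2-iodo-3,4,5-trimethoxyphenyl acetate + 4 1-ethynyl-2-methoxybenzene (2-ethynylanisole) + 5 carbon monoxide
Product: 6 2-[3-(2-methoxyphenyl)prop-2-ynoyl]-3,4,5-trimethoxyphenyl acetate
Conditions: PdCl2(PPh3)2 (5 mol %), Et3N (3 equiv), CO (5 bar), THF, 50 °C, no copper cocatalyst
Reagents that add atoms: carbon monoxide (compound 5), [C-]#[O+]; 1-ethynyl-2-methoxybenzene (compound 4), COc1ccccc1C#C
Why: In a carbonylative Sonogashira coupling, oxidative addition of the C–I bond to zerovalent palladium, CO insertion (fast at a doubly ortho-substituted aryl–palladium bond, while direct alkynylation is slow without copper), amine-assisted transfer of the alkyne to the acyl complex of divalent palladium and reductive elimination should join the three components at the future C4 and form both C4a–C4 and C4–C3.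

Step 3
Reactants: 6 2-[3-(2-methoxyphenyl)prop-2-ynoyl]-3,4,5-trimethoxyphenyl acetate
Product: 7 3-iodo-7,8-dimethoxy-2-(2-methoxyphenyl)-4-oxo-4H-chromen-5-yl acetate
Conditions: ICl (1.5 equiv, 1 M in CH2Cl2), CH2Cl2, −78 °C → rt, dark; aq. Na2S2O3
Reagents that add atoms: iodine monochloride, ICl
Why: Iodine monochloride should turn the triple bond into an iodonium (β-iodovinyl cation) whose positive charge sits on the alkyne carbon bonded to ring B (future C2), remote from the carbonyl group and stabilised by the 2-methoxyphenyl group; the oxygen of the OMe group ortho to the acyl group on ring A attacks this carbon anti to iodine, and chloride then removes the methyl of the resulting methyloxonium ion by SN2 attack (as CH3Cl), which makes the closure irreversible. The closest known reaction type is the iodine monochloride-induced cyclization of 2-methoxyaryl alkynyl ketones to 3-iodochromones. Ring C closes in the 6-endo-dig mode and O1–C2 and C3–I form together; no stereocentre is formed. The step needs three selectivities: (a) the right oxygen, secured because the acetate oxygen on the other ortho position is deactivated by its own carbonyl group (that carbonyl oxygen could only close an eight-membered ring) and the two other OMe groups of ring A cannot reach the alkyne, so O1 ends up next to the 8-OMe/7-OMe pair and the 5-oxygen stays acylated; (b) 6-endo closure from ring A over 5-endo closure by the 2'-OMe of ring B, which would have to attack the alkyne carbon next to the carbonyl group, where positive charge is destabilised; (c) alkyne activation over iodination of the electron-rich rings, which low temperature and a small excess of ICl should secure.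

Step 4
Reactants: 7 3-iodo-7,8-dimethoxy-2-(2-methoxyphenyl)-4-oxo-4H-chromen-5-yl acetate
Product: 9 5-hydroxy-3,7,8-trimethoxy-2-(2-methoxyphenyl)-4H-chromen-4-one (5-hydroxy-3,7,8,2'-tetramethoxyflavone), via 5-hydroxy-3-iodoflavone 8 (not isolated)
Conditions: CuI (10 mol %), 3,4,7,8-tetramethyl-1,10-phenanthroline (20 mol %), Cs2CO3 (3 equiv), MeOH/toluene 1:1, 80–100 °C, sealed tube; then dil. aq. HCl work-up
Reagents that add atoms: methanol, CO
Why: Ullmann-type C–O coupling of the vinylic C3–I bond with methanol under catalysis by monovalent copper and a phenanthroline ligand should install the 3-OMe, while the faster methanolysis of the aryl acetate frees the 5-oxygen as its caesium phenoxide, whose donation into the C4 carbonyl group also lowers the risk of methoxide addition at C2; acidic work-up gives the chelated 5-OH.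

**Compound list**
1 | 3,4,5-trimethoxyphenol | COc1cc(O)cc(OC)c1OC | starting material
2 | 2-iodo-3,4,5-trimethoxyphenol | COc1cc(O)c(I)c(OC)c1OC | intermediate
3 | 2-iodo-3,4,5-trimethoxyphenyl acetate | COc1cc(OC(C)=O)c(I)c(OC)c1OC | intermediate
4 | 1-ethynyl-2-methoxybenzene (2-ethynylanisole) | COc1ccccc1C#C | starting material
5 | carbon monoxide | [C-]#[O+] | starting material
6 | 2-[3-(2-methoxyphenyl)prop-2-ynoyl]-3,4,5-trimethoxyphenyl acetate | COc1ccccc1C#CC(=O)c1c(OC(C)=O)cc(OC)c(OC)c1OC | intermediate
7 | 3-iodo-7,8-dimethoxy-2-(2-methoxyphenyl)-4-oxo-4H-chromen-5-yl acetate | COc1ccccc1-c1oc2c(OC)c(OC)cc(OC(C)=O)c2c(=O)c1I | intermediate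
8 | 5-hydroxy-3-iodo-7,8-dimethoxy-2-(2-methoxyphenyl)-4H-chromen-4-one (present as its caesium phenoxide) | COc1ccccc1-c1oc2c(OC)c(OC)cc(O)c2c(=O)c1I | intermediate
9 | 5-hydroxy-3,7,8-trimethoxy-2-(2-methoxyphenyl)-4H-chromen-4-one (achiral) | COc1ccccc1-c1oc2c(OC)c(OC)cc(O)c2c(=O)c1OC | target

**Totals and risks**
Total step count: 4. Longest linear sequence: 4 steps (from 3,4,5-trimethoxyphenol).

Steps most likely to fail:

1. Step 4. The coupling may lose iodine reductively, methoxide may add to C2 and open the pyranone, or the 5-phenoxide/4-carbonyl chelate may tie up the copper. The fallback sets out from 7 and comes back at 9. Miyaura borylation of 7 (B2pin2, PdCl2(dppf), KOAc, dioxane, 80 °C) should give 7,8-dimethoxy-2-(2-methoxyphenyl)-4-oxo-3-(4,4,5,5-tetramethyl-1,3,2-dioxaborolan-2-yl)-4H-chromen-5-yl acetate F1. Oxidation with H2O2 and aq. NaOH in THF at 0 °C, which should also hydrolyse the acetate, would give 3,5-dihydroxy-7,8-dimethoxy-2-(2-methoxyphenyl)-4H-chromen-4-one F2. MeI (1.05 equiv) and K2CO3 in acetone at rt should then methylate only the 3-OH, because the 5-OH is held in the six-membered hydrogen bond to the C4 carbonyl group, and give 9.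

2. Step 3. Iodination of the electron-rich rings, 5-endo participation of the ring B methoxy group or plain addition of ICl across the triple bond may compete with the 6-endo closure. The fallback sets out from 6 and comes back at 7; it separates ring closure from iodination. BCl3 (1.2 equiv, CH2Cl2, −78 → 0 °C) should cleave only the methyl ether that is chelated with the ynone carbonyl group and give 3-hydroxy-4,5-dimethoxy-2-[3-(2-methoxyphenyl)prop-2-ynoyl]phenyl acetate F3. TfOH (cat.) in CH2Cl2 should close it 6-endo; acid is chosen so that no base can move the acetyl group between the two oxygens. This would give 7,8-dimethoxy-2-(2-methoxyphenyl)-4-oxo-4H-chromen-5-yl acetate F4. I2 with (NH4)2Ce(NO3)6 in MeCN should then iodinate C3, the nucleophilic carbon of the vinylogous ester, and give 7.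

3. Step 2. Direct alkynylation without uptake of CO at the hindered iodide, or amine-induced loss of the acetate followed by closure through the wrong oxygen, may erode the ynone. The fallback sets out from 1 and comes back at 6, so that iodide 3 is not needed. Ortho-formylation of 1 (MgCl2, Et3N, paraformaldehyde, MeCN, reflux) should give 6-hydroxy-2,3,4-trimethoxybenzaldehyde F5. Lithium (2-methoxyphenyl)acetylide F6 (from 4 and n-BuLi, 2.2 equiv, THF, −78 → 0 °C) should add to it and give racemic 2-[1-hydroxy-3-(2-methoxyphenyl)prop-2-yn-1-yl]-3,4,5-trimethoxyphenol F7. Ac2O (1.05 equiv) and Et3N in CH2Cl2 at 0 °C should acetylate the phenol only, to racemic 2-[1-hydroxy-3-(2-methoxyphenyl)prop-2-yn-1-yl]-3,4,5-trimethoxyphenyl acetate F8. MnO2 in CH2Cl2 at rt should oxidise the propargylic alcohol to 6.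

**Further compounds**
F1 | step 4 | 7,8-dimethoxy-2-(2-methoxyphenyl)-4-oxo-3-(4,4,5,5-tetramethyl-1,3,2-dioxaborolan-2-yl)-4H-chromen-5-yl acetate | COc1ccccc1-c1oc2c(OC)c(OC)cc(OC(C)=O)c2c(=O)c1B1OC(C)(C)C(C)(C)O1
F2 | step 4 | 3,5-dihydroxy-7,8-dimethoxy-2-(2-methoxyphenyl)-4H-chromen-4-one | COc1ccccc1-c1oc2c(OC)c(OC)cc(O)c2c(=O)c1O
F3 | step 3 | 3-hydroxy-4,5-dimethoxy-2-[3-(2-methoxyphenyl)prop-2-ynoyl]phenyl acetate | COc1ccccc1C#CC(=O)c1c(OC(C)=O)cc(OC)c(OC)c1O
F4 | step 3 | 7,8-dimethoxy-2-(2-methoxyphenyl)-4-oxo-4H-chromen-5-yl acetate | COc1ccccc1-c1cc(=O)c2c(OC(C)=O)cc(OC)c(OC)c2o1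
F5 | step 2 | 6-hydroxy-2,3,4-trimethoxybenzaldehyde | COc1cc(O)c(C=O)c(OC)c1OC
F6 | step 2 | lithium (2-methoxyphenyl)acetylide | [Li]C#Cc1ccccc1OC
F7 | step 2 | 2-[1-hydroxy-3-(2-methoxyphenyl)prop-2-yn-1-yl]-3,4,5-trimethoxyphenol (racemic) | COc1ccccc1C#CC(O)c1c(O)cc(OC)c(OC)c1OC
F8 | step 2 | 2-[1-hydroxy-3-(2-methoxyphenyl)prop-2-yn-1-yl]-3,4,5-trimethoxyphenyl acetate (racemic) | COc1ccccc1C#CC(O)c1c(OC(C)=O)cc(OC)c(OC)c1OC
A1 | direct plan | 1,2,3,5-tetramethoxybenzene | COc1cc(OC)c(OC)c(OC)c1
A2 | direct plan | methoxyacetyl chloride | COCC(Cl)=O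
A3 | direct plan | 1-(2-hydroxy-3,4,6-trimethoxyphenyl)-2-methoxyethan-1-one | COCC(=O)c1c(O)c(OC)c(OC)cc1OC
A4 | direct plan | 2-methoxybenzoyl chloride | COc1ccccc1C(Cl)=O
A5 | direct plan | 3,5,7,8-tetramethoxy-2-(2-methoxyphenyl)-4H-chromen-4-one | COc1ccccc1-c1oc2c(OC)c(OC)cc(OC)c2c(=O)c1OC
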